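**Strategy**

The furofuran is traced back to a cis-fused 6-aryl-3,7-dioxabicyclo[3.3.0]octan-2-one. Its aryl-bearing tetrahydrofuran ring (O, C7', C8', C8, C9; lignan locants, the primed half carries the two-unit chain) is grown from a cyclopropane: the donor–acceptor cyclopropane C7'–C8'–C8, fused to the future second ring as a γ-lactone and carrying a formyl group (C9) on C8, undergoes Cloke–Wilson ring expansion, which trades the C7'–C8 bond for C7'–O. The step exploits the benzylic, cation-stabilising C7' beside the doubly acylated C8; C8', set by asymmetric cyclopropanation, then steers C7' and C8. Friedel–Crafts arylation of the lactol completes the core; Evans glycolate aldols, two followed by Mitsunobu inversion, build the three arylglycerol ethers.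

Key step: step 6

Remark: C7–C9 denote the furofuran half whose syringyl ring carries one arylglycerol unit (unit A), C7'–C9' the half whose ring carries unit B, which in turn carries unit C on its guaiacyl oxygen (locants 7A, 8A, 9A and so on inside the units); sinapyl alcohol and isoeugenol are used as E isomers, and in step 5 the catalyst antipode that gives the 5R lactone is meant.

**Route**

Step 1
Reactants: 1 (E)-sinapyl alcohol
Product: 2 (E)-3-[4-(benzyloxy)-3,5-dimethoxyphenyl]prop-2-en-1-ol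
Conditions: BnBr, K2CO3, acetone, reflux
Reagents that add atoms: benzyl bromide, BrCc1ccccc1
Why: Williamson ether synthesis in which K2CO3 deprotonates only the phenol, so the allylic alcohol stays free and the benzyl ether marks this aryl ring for later differentiation.

Step 2
Reactants: 2 (E)-3-[4-(benzyloxy)-3,5-dimethoxyphenyl]prop-2-en-1-ol
Product: 3 (E)-3-[4-(benzyloxy)-3,5-dimethoxyphenyl]prop-2-en-1-yl bromoacetate
Conditions: bromoacetyl bromide, NaHCO3, MeCN, 0 °C
Reagents that add atoms: bromoacetyl bromide, BrCC(Br)=O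
Why: O-acylation of the primary allylic alcohol by the acid bromide, with NaHCO3 scavenging HBr so that the ionisable cinnamyl ester is not exposed to acid.

Step 3
Reactants: 3 (E)-3-[4-(benzyloxy)-3,5-dimethoxyphenyl]prop-2-en-1-yl bromoacetate
Product: 4 (E)-3-[4-(benzyloxy)-3,5-dimethoxyphenyl]prop-2-en-1-yl diazoacetate
Conditions: N,N'-ditosylhydrazine, DBU, THF, 0 °C
Reagents that add atoms: N,N'-ditosylhydrazine, Cc1ccc(cc1)S(=O)(=O)NNS(=O)(=O)c1ccc(C)cc1
Why: Diazoacetate synthesis by N-alkylation of the bis-sulfonyl hydrazine with the bromoacetate and base-induced loss of two sulfinate ions, a standard mild route that tolerates the styrene and the aryl ethers.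

Step 4
Reactants: 4 (E)-3-[4-(benzyloxy)-3,5-dimethoxyphenyl]prop-2-en-1-yl diazoacetate
Product: 6 (E)-3-[4-(benzyloxy)-3,5-dimethoxyphenyl]prop-2-en-1-yl 2-diazo-3-oxopropanoate, via diazo iminium chloride 5 (not isolated)
Conditions: (chloromethylene)dimethyliminium chloride, CHCl3, 0 °C → rt; then 10% aq. AcOH, rt
Reagents that add atoms: (chloromethylene)dimethyliminium chloride, ClC=[N+](C)C.[Cl-]; water, O
Why: Vilsmeier C-formylation of the nucleophilic diazo carbon followed by hydrolysis of the iminium salt, the usual entry to α-formyl-α-diazoacetates, the diazo carbon being far more reactive at 0 °C than the styrene or the trialkoxyarene.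

Step 5
Reactants: 6 (E)-3-[4-(benzyloxy)-3,5-dimethoxyphenyl]prop-2-en-1-yl 2-diazo-3-oxopropanoate
Product: 7 (1S,5R,6S)-6-[4-(benzyloxy)-3,5-dimethoxyphenyl]-2-oxo-3-oxabicyclo[3.1.0]hexane-1-carbaldehyde
Conditions: [Co(Por*)] (2 mol%; divalent cobalt complex of the D2-symmetric chiral porphyrin Por* = 5,15-bis(3,5-di-tert-butylphenyl)-10,20-bis[2,6-bis(2,2-dimethylcyclopropanecarboxamido)phenyl]porphyrinate, as the enantiomer that gives the 5R lactone), toluene, rt
Reagents that add atoms: none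
Why: Asymmetric intramolecular cyclopropanation of an allyl α-acceptor-α-diazoacetate by cobalt metalloradical catalysis, in which the cobalt-bound carbon radical adds 5-exo to the alkene (this C8–C8' bond fixes C8' inside the chiral porphyrin pocket) and 3-exo closure on the benzylic radical places the aryl group exo.

Step 6
Reactants: 7 (1S,5R,6S)-6-[4-(benzyloxy)-3,5-dimethoxyphenyl]-2-oxo-3-oxabicyclo[3.1.0]hexane-1-carbaldehyde
Product: 8 (5R,6S)-6-[4-(benzyloxy)-3,5-dimethoxyphenyl]-3,7-dioxabicyclo[3.3.0]oct-1(8)-en-2-one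
Conditions: Sc(OTf)3 (5 mol%), CH2Cl2, 0 °C → rt
Reagents that add atoms: none
Why: Sc(OTf)3 binds the formyl and lactone carbonyls of the 1,1-diacylcyclopropane and heterolyses the benzylic C7'–C8 bond to a zwitterion (aryl-stabilised cation at C7', formyl-lactone enolate at C8) whose formyl oxygen captures the cation, a Cloke–Wilson cyclopropyl-aldehyde to 2,3-dihydrofuran rearrangement as known for 2-aryl-1-formylcyclopropane-1-carboxylates. The new O–C7' bond closes the ring O–C7'–C8'–C8=C9 by 5-exo-trig O-attack of the enolate on the benzylic cation, so the three-membered ring C7'–C8'–C8 becomes the five-membered ring by gaining C9 and O. C8' is not touched and keeps the configuration set in step 5, and the new stereocentre C7' is controlled by C8', the aryl group going trans to the C9' methylene on the exo face of the bicycle; reversible ionisation of the benzylic vinylogous ester lets any cis isomer drain to the trans isomer, so the step is also indifferent to the configuration of C7' in 7. The selectivity needed is cleavage of C7'–C8 instead of C8'–C8 and closure through the formyl instead of the lactone oxygen: only C7' carries a cation-stabilising aryl group, and the lactone carbonyl is held in its ring and cannot reach C7'.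

Step 7
Reactants: 8 (5R,6S)-6-[4-(benzyloxy)-3,5-dimethoxyphenyl]-3,7-dioxabicyclo[3.3.0]oct-1(8)-en-2-one
Product: 9 (1R,5R,6S)-6-[4-(benzyloxy)-3,5-dimethoxyphenyl]-3,7-dioxabicyclo[3.3.0]octan-2-one
Conditions: H2 (1 atm), 10% Pd/C, 2,2'-bipyridyl (0.5 equiv), EtOAc–MeOH, rt
Reagents that add atoms: none
Why: Catalytic hydrogenation of the electron-poor enol ether should give the cis-fused bicycle (the only unstrained fusion, and C8–H remains epimerisable α to the lactone), with 2,2'-bipyridyl added to suppress hydrogenolysis of the aryl benzyl ether and of the benzylic C7'–O bond.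

Step 8
Reactants: 9 (1R,5R,6S)-6-[4-(benzyloxy)-3,5-dimethoxyphenyl]-3,7-dioxabicyclo[3.3.0]octan-2-one
Product: 10 (1R,5R,6S)-6-[4-(benzyloxy)-3,5-dimethoxyphenyl]-3,7-dioxabicyclo[3.3.0]octan-2-ol (lactol; both anomers)
Conditions: i-Bu2AlH (1.1 equiv), CH2Cl2, −78 °C; aq. potassium sodium tartrate
Reagents that add atoms: none
Why: Half-reduction of the γ-lactone to the lactol, the aluminium hemiacetal being stable at −78 °C until work-up.

Step 9
Reactants: 10 lactol; 11 2,6-dimethoxyphenol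
Product: 12 (+)-syringaresinol mono-O-benzyl ether, 4-[(1S,3aR,4S,6aR)-4-(4-benzyloxy-3,5-dimethoxyphenyl)tetrahydro-1H,3H-furo[3,4-c]furan-1-yl]-2,6-dimethoxyphenol (7S,8R,7'S,8'R; benzyl on O4')
Conditions: 11 (3 equiv), BF3·OEt2 (0.3 equiv), 4 Å MS, CH2Cl2, −30 → 0 °C; Et3N quench
Reagents that add atoms: none
Why: Friedel–Crafts C-arylation of the bicyclic oxocarbenium ion by the para carbon of 2,6-dimethoxyphenol, as known for the related lactol samin, with attack on the convex face anti to the cis-fused ring so that the new aryl group is exo (C7 = S) and its phenol is delivered free.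

Step 10
Reactants: 12 (+)-syringaresinol mono-O-benzyl ether; 13 (R)-4-benzyl-3-(chloroacetyl)oxazolidin-2-one
Product: 14 (R)-4-benzyl-3-{[4-((1S,3aR,4S,6aR)-4-(4-benzyloxy-3,5-dimethoxyphenyl)tetrahydro-1H,3H-furo[3,4-c]furan-1-yl)-2,6-dimethoxyphenoxy]acetyl}oxazolidin-2-one
Conditions: K2CO3, NaI (0.1 equiv), acetone, 45 °C
Reagents that add atoms: none
Why: Williamson alkylation of the only free phenoxide by the α-chloro imide with Finkelstein activation by iodide, SN2 at the α-halo carbonyl being faster than acyl transfer.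

Step 11
Reactants: 15 vanillin
Product: 16 3-methoxy-4-(triisopropylsilyloxy)benzaldehyde
Conditions: i-Pr3SiCl, imidazole, DMF, rt
Reagents that add atoms: chlorotriisopropylsilane, CC(C)[Si](Cl)(C(C)C)C(C)C
Why: Silylation of the phenol to an ether that survives hydrogenolysis, carbonate and borohydride and is removed at the end by fluoride.

Step 12
Reactants: 14 aryloxyacetyl imide; 16 3-methoxy-4-(triisopropylsilyloxy)benzaldehyde
Product: 17 syn-aldol adduct, (R)-4-benzyl-3-[(2R,3S)-2-aryloxy-3-hydroxy-3-(3-methoxy-4-triisopropylsilyloxyphenyl)propanoyl]oxazolidin-2-one (aryloxy = O4 of 4'-O-benzylsyringaresinol)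
Conditions: Bu2BOTf (1.2 equiv), i-Pr2NEt (1.4 equiv), CH2Cl2, −78 → 0 °C; then 16, −78 → 0 °C; pH 7 buffer, MeOH, 30% H2O2, 0 °C
Reagents that add atoms: none
Why: Evans boron glycolate syn-aldol in which the Z boron enolate reacts through a Zimmerman–Traxler chair on the face away from the benzyl group of the (R)-auxiliary, setting C8A and C7A in the threo (7S,8S) sense.

Step 13
Reactants: 17 syn-aldol adduct
Product: 18 4'-O-benzylsyringaresinol 4-O-[(1S,2S)-1,3-dihydroxy-1-(3-methoxy-4-triisopropylsilyloxyphenyl)propan-2-yl] ether (unit A threo)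
Conditions: LiBH4, MeOH (1 equiv), THF, 0 °C
Reagents that add atoms: none
Why: Reductive removal of the Evans auxiliary by hydride attack on the exocyclic imide carbonyl, which gives the primary alcohol without touching either new stereocentre.

Step 14
Reactants: 18 unit A threo diol benzyl ether
Product: 19 syringaresinol 4-O-[(1S,2S)-1,3-dihydroxy-1-(3-methoxy-4-triisopropylsilyloxyphenyl)propan-2-yl] ether with free 4'-OH
Conditions: H2 (1 atm), 10% Pd/C, EtOAc, rt
Reagents that add atoms: none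
Why: Hydrogenolysis of the phenolic benzyl ether, which is much faster in neutral EtOAc than cleavage of the benzylic alcohol or of the furofuran C–O bonds and is placed before the benzylic alcohol is esterified.

Step 15
Reactants: 19 phenol diol; 13 (R)-4-benzyl-3-(chloroacetyl)oxazolidin-2-one
Product: 20 imide diol, 19 carrying the CH2C(O)-[(R)-4-benzyl-2-oxooxazolidin-3-yl] group on O4'
Conditions: K2CO3, NaI (0.1 equiv), acetone, 45 °C
Reagents that add atoms: none
Why: Williamson alkylation that is chemoselective for the phenoxide because carbonate does not deprotonate the 1,3-diol.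

Step 16
Reactants: 20 imide diol
Product: 21 unit A erythro (7R,8S) bis(4-nitrobenzoate) of 20
Conditions: 4-nitrobenzoic acid (3 equiv), PPh3 (3 equiv), DIAD (3 equiv), THF, 0 °C → rt
Reagents that add atoms: 4-nitrobenzoic acid, OC(=O)c1ccc(cc1)[N+](=O)[O-]
Why: Double Mitsunobu esterification in which the primary alcohol is acylated and the benzylic alkoxyphosphonium ion is displaced by carboxylate with inversion (C7A S to R, threo to erythro), the acidic and poorly participating 4-nitrobenzoate favouring direct SN2 displacement.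

Step 17
Reactants: 22 (E)-isoeugenol; 23 (S)-4-benzyl-3-(chloroacetyl)oxazolidin-2-one
Product: 24 (S)-4-benzyl-3-{[2-methoxy-4-((E)-prop-1-enyl)phenoxy]acetyl}oxazolidin-2-one
Conditions: K2CO3, NaI (0.1 equiv), acetone, 45 °C
Reagents that add atoms: none
Why: Williamson alkylation of the guaiacol-type phenoxide, the propenyl group serving as a masked aldehyde that is inert to the enolisation conditions to come.

Step 18
Reactants: 24 aryloxyacetyl imide; 16 3-methoxy-4-(triisopropylsilyloxy)benzaldehyde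
Product: 25 syn-aldol adduct, (S)-4-benzyl-3-[(2S,3R)-3-hydroxy-2-(2-methoxy-4-((E)-prop-1-enyl)phenoxy)-3-(3-methoxy-4-triisopropylsilyloxyphenyl)propanoyl]oxazolidin-2-one
Conditions: Bu2BOTf (1.2 equiv), i-Pr2NEt (1.4 equiv), CH2Cl2, −78 → 0 °C; then 16, −78 → 0 °C; pH 7 buffer, MeOH, 30% H2O2, 0 °C
Reagents that add atoms: none
Why: Evans boron glycolate syn-aldol with the (S)-auxiliary, which sets C8C and C7C in the threo (7R,8R) sense by the same Zimmerman–Traxler control as in step 12.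

Step 19
Reactants: 25 syn-aldol adduct
Product: 26 (1R,2R)-2-[2-methoxy-4-((E)-prop-1-enyl)phenoxy]-1-(3-methoxy-4-triisopropylsilyloxyphenyl)propane-1,3-diol
Conditions: LiBH4, MeOH (1 equiv), THF, 0 °C
Reagents that add atoms: none
Why: Reductive cleavage of the imide to the primary alcohol with release of the auxiliary and no effect on the alkene or the silyl ether.

Step 20
Reactants: 26 threo diol
Product: 27 (1S,2R)-2-[2-methoxy-4-((E)-prop-1-enyl)phenoxy]-1-(3-methoxy-4-triisopropylsilyloxyphenyl)propane-1,3-diyl bis(4-nitrobenzoate)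
Conditions: 4-nitrobenzoic acid (3 equiv), PPh3 (3 equiv), DIAD (3 equiv), THF, 0 °C → rt
Reagents that add atoms: 4-nitrobenzoic acid, OC(=O)c1ccc(cc1)[N+](=O)[O-]
Why: Double Mitsunobu esterification with SN2 inversion at the benzylic carbon (C7C R to S), giving the erythro unit with both hydroxyls protected.

Step 21
Reactants: 27 erythro bis(4-nitrobenzoate) propenyl arene
Product: 28 (1S,2R)-2-(4-formyl-2-methoxyphenoxy)-1-(3-methoxy-4-triisopropylsilyloxyphenyl)propane-1,3-diyl bis(4-nitrobenzoate)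
Conditions: OsO4 (2 mol%), NaIO4 (4 equiv), 2,6-lutidine, dioxane–H2O, rt
Reagents that add atoms: sodium periodate (terminal oxidant, oxygen delivered through OsO4), [Na+].[O-]I(=O)(=O)=O
Why: Lemieux–Johnson cleavage, osmylation of the styrenic alkene and periodate scission of the diol, unmasks the aldehyde without affecting esters or the silyl ether.

Step 22
Reactants: 21 unit A erythro bis(4-nitrobenzoate) imide; 28 aldehyde carrying unit C
Product: 29 fully protected syn-aldol adduct (unit B as (2R,3S)-3-hydroxy-2-aryloxypropanoyl imide)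
Conditions: Bu2BOTf (1.2 equiv), i-Pr2NEt (1.4 equiv), CH2Cl2, −78 → 0 °C; then 28 (1.3 equiv), −78 → 0 °C; pH 7 buffer, MeOH, 30% H2O2, 0 °C
Reagents that add atoms: none
Why: Evans boron glycolate syn-aldol as the fragment coupling, the (R)-auxiliary alone setting C8B and C7B (both S, threo) because the aldehyde has no α-stereocentre.

Step 23
Reactants: 29 fully protected syn-aldol adduct
Product: 30 bis(triisopropylsilyl) ether of the target at the two guaiacyl phenols
Conditions: LiBH4 (excess), MeOH, THF, 0 °C → rt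
Reagents that add atoms: none
Why: Borohydride reduction that converts the imide to the primary alcohol of unit B and cleaves the four activated 4-nitrobenzoates reductively in the same operation, leaving nitro groups, silyl ethers and benzylic ethers alone.

Step 24
Reactants: 30 bis(triisopropylsilyl) ether
Product: 31 target CNP0316493.3
Conditions: Bu4NF (2.5 equiv), AcOH (2.5 equiv), THF, 0 °C
Reagents that add atoms: none
Why: Fluoride cleavage of the two aryl silyl ethers, buffered with acetic acid so that the p-hydroxybenzyl alcohols are not exposed to base.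

**Compound list**

1 | (E)-sinapyl alcohol | COc1cc(/C=C/CO)cc(OC)c1O | starting material
2 | (E)-3-[4-(benzyloxy)-3,5-dimethoxyphenyl]prop-2-en-1-ol | COc1cc(/C=C/CO)cc(OC)c1OCc1ccccc1 | intermediate
3 | (E)-3-[4-(benzyloxy)-3,5-dimethoxyphenyl]prop-2-en-1-yl bromoacetate | COc1cc(/C=C/COC(=O)CBr)cc(OC)c1OCc1ccccc1 | intermediate
4 | (E)-3-[4-(benzyloxy)-3,5-dimethoxyphenyl]prop-2-en-1-yl diazoacetate | COc1cc(/C=C/COC(=O)C=[N+]=[N-])cc(OC)c1OCc1ccccc1 | intermediate
5 | diazo iminium chloride (dimethyliminium adduct of 4 at the diazo carbon) | COc1cc(/C=C/COC(=O)C(C=[N+](C)C)=[N+]=[N-])cc(OC)c1OCc1ccccc1.[Cl-] | intermediate (not isolated)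
6 | (E)-3-[4-(benzyloxy)-3,5-dimethoxyphenyl]prop-2-en-1-yl 2-diazo-3-oxopropanoate | COc1cc(/C=C/COC(=O)C(C=O)=[N+]=[N-])cc(OC)c1OCc1ccccc1 | intermediate
7 | (1S,5R,6S)-6-[4-(benzyloxy)-3,5-dimethoxyphenyl]-2-oxo-3-oxabicyclo[3.1.0]hexane-1-carbaldehyde | O=C[C@@]12C(=O)OC[C@@H]1[C@H]2c1cc(OC)c(OCc2ccccc2)c(OC)c1 | intermediate
8 | (5R,6S)-6-[4-(benzyloxy)-3,5-dimethoxyphenyl]-3,7-dioxabicyclo[3.3.0]oct-1(8)-en-2-one | O=C1OC[C@H]2C1=CO[C@@H]2c1cc(OC)c(OCc2ccccc2)c(OC)c1 | intermediate
9 | (1R,5R,6S)-6-[4-(benzyloxy)-3,5-dimethoxyphenyl]-3,7-dioxabicyclo[3.3.0]octan-2-one | O=C1OC[C@H]2[C@@H]1CO[C@@H]2c1cc(OC)c(OCc2ccccc2)c(OC)c1 | intermediate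
10 | (1R,5R,6S)-6-[4-(benzyloxy)-3,5-dimethoxyphenyl]-3,7-dioxabicyclo[3.3.0]octan-2-ol (both anomers) | OC1OC[C@H]2[C@@H]1CO[C@@H]2c1cc(OC)c(OCc2ccccc2)c(OC)c1 | intermediate
11 | 2,6-dimethoxyphenol | COc1cccc(OC)c1O | starting material
12 | (+)-syringaresinol 4'-O-benzyl ether (7S,8R,7'S,8'R) | COc1cc(cc(OC)c1O)[C@H]1OC[C@H]2[C@@H]1CO[C@@H]2c1cc(OC)c(OCc2ccccc2)c(OC)c1 | intermediate
13 | (R)-4-benzyl-3-(chloroacetyl)oxazolidin-2-one | ClCC(=O)N1[C@H](Cc2ccccc2)COC1=O | starting material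
14 | 4'-O-benzylsyringaresinol 4-O-CH2C(O)-[(R)-4-benzyl-2-oxooxazolidin-3-yl] | COc1cc(cc(OC)c1OCC(=O)N1[C@H](Cc2ccccc2)COC1=O)[C@H]1OC[C@H]2[C@@H]1CO[C@@H]2c1cc(OC)c(OCc2ccccc2)c(OC)c1 | intermediate
15 | vanillin | COc1cc(C=O)ccc1O | starting material
16 | 3-methoxy-4-(triisopropylsilyloxy)benzaldehyde | COc1cc(C=O)ccc1O[Si](C(C)C)(C(C)C)C(C)C | intermediate
17 | unit A syn-aldol adduct ((2R,3S)-propanoyl imide, (R)-auxiliary) on O4 of 4'-O-benzylsyringaresinol | COc1cc([C@H](O)[C@H](C(=O)N2[C@H](Cc3ccccc3)COC2=O)Oc2c(OC)cc([C@H]3OC[C@H]4[C@@H]3CO[C@@H]4c3cc(OC)c(OCc4ccccc4)c(OC)c3)cc2OC)ccc1O[Si](C(C)C)(C(C)C)C(C)C | intermediate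
18 | 4'-O-benzylsyringaresinol 4-O-[threo-(7S,8S)-4-O-triisopropylsilylguaiacylglycerol-8-yl] ether | COc1cc([C@H](O)[C@H](CO)Oc2c(OC)cc([C@H]3OC[C@H]4[C@@H]3CO[C@@H]4c3cc(OC)c(OCc4ccccc4)c(OC)c3)cc2OC)ccc1O[Si](C(C)C)(C(C)C)C(C)C | intermediate
19 | syringaresinol 4-O-[threo-(7S,8S)-4-O-triisopropylsilylguaiacylglycerol-8-yl] ether (4'-OH free) | COc1cc([C@H](O)[C@H](CO)Oc2c(OC)cc([C@H]3OC[C@H]4[C@@H]3CO[C@@H]4c3cc(OC)c(O)c(OC)c3)cc2OC)ccc1O[Si](C(C)C)(C(C)C)C(C)C | intermediate
20 | 19 with CH2C(O)-[(R)-4-benzyl-2-oxooxazolidin-3-yl] on O4' | COc1cc([C@H](O)[C@H](CO)Oc2c(OC)cc([C@H]3OC[C@H]4[C@@H]3CO[C@@H]4c3cc(OC)c(OCC(=O)N4[C@H](Cc5ccccc5)COC4=O)c(OC)c3)cc2OC)ccc1O[Si](C(C)C)(C(C)C)C(C)C | intermediate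
21 | unit A erythro-(7R,8S) 7,9-bis(4-nitrobenzoate) of 20 | COc1cc([C@@H](OC(=O)c2ccc(cc2)[N+](=O)[O-])[C@H](COC(=O)c2ccc(cc2)[N+](=O)[O-])Oc2c(OC)cc([C@H]3OC[C@H]4[C@@H]3CO[C@@H]4c3cc(OC)c(OCC(=O)N4[C@H](Cc5ccccc5)COC4=O)c(OC)c3)cc2OC)ccc1O[Si](C(C)C)(C(C)C)C(C)C | intermediate
22 | (E)-isoeugenol | C/C=C/c1ccc(O)c(OC)c1 | starting material
23 | (S)-4-benzyl-3-(chloroacetyl)oxazolidin-2-one | ClCC(=O)N1[C@@H](Cc2ccccc2)COC1=O | starting material
24 | (S)-4-benzyl-3-{[2-methoxy-4-((E)-prop-1-enyl)phenoxy]acetyl}oxazolidin-2-one | C/C=C/c1ccc(OCC(=O)N2[C@@H](Cc3ccccc3)COC2=O)c(OC)c1 | intermediate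
25 | unit C syn-aldol adduct ((2S,3R)-propanoyl imide, (S)-auxiliary) | C/C=C/c1ccc(O[C@H](C(=O)N2[C@@H](Cc3ccccc3)COC2=O)[C@H](O)c2ccc(O[Si](C(C)C)(C(C)C)C(C)C)c(OC)c2)c(OC)c1 | intermediate
26 | (1R,2R)-2-[2-methoxy-4-((E)-prop-1-enyl)phenoxy]-1-(3-methoxy-4-triisopropylsilyloxyphenyl)propane-1,3-diol | C/C=C/c1ccc(O[C@H](CO)[C@H](O)c2ccc(O[Si](C(C)C)(C(C)C)C(C)C)c(OC)c2)c(OC)c1 | intermediate
27 | (1S,2R)-2-[2-methoxy-4-((E)-prop-1-enyl)phenoxy]-1-(3-methoxy-4-triisopropylsilyloxyphenyl)propane-1,3-diyl bis(4-nitrobenzoate) | C/C=C/c1ccc(O[C@H](COC(=O)c2ccc(cc2)[N+](=O)[O-])[C@@H](OC(=O)c2ccc(cc2)[N+](=O)[O-])c2ccc(O[Si](C(C)C)(C(C)C)C(C)C)c(OC)c2)c(OC)c1 | intermediate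
28 | (1S,2R)-2-(4-formyl-2-methoxyphenoxy)-1-(3-methoxy-4-triisopropylsilyloxyphenyl)propane-1,3-diyl bis(4-nitrobenzoate) | O=Cc1ccc(O[C@H](COC(=O)c2ccc(cc2)[N+](=O)[O-])[C@@H](OC(=O)c2ccc(cc2)[N+](=O)[O-])c2ccc(O[Si](C(C)C)(C(C)C)C(C)C)c(OC)c2)c(OC)c1 | intermediate
29 | fully protected unit B syn-aldol adduct (A and C as erythro bis(4-nitrobenzoates), two silyl ethers, (R)-auxiliary) | COc1cc([C@@H](OC(=O)c2ccc(cc2)[N+](=O)[O-])[C@H](COC(=O)c2ccc(cc2)[N+](=O)[O-])Oc2c(OC)cc([C@H]3OC[C@H]4[C@@H]3CO[C@@H]4c3cc(OC)c(O[C@@H](C(=O)N4[C@H](Cc5ccccc5)COC4=O)[C@@H](O)c4ccc(O[C@H](COC(=O)c5ccc(cc5)[N+](=O)[O-])[C@@H](OC(=O)c5ccc(cc5)[N+](=O)[O-])c5ccc(O[Si](C(C)C)(C(C)C)C(C)C)c(OC)c5)c(OC)c4)c(OC)c3)cc2OC)ccc1O[Si](C(C)C)(C(C)C)C(C)C | intermediate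
30 | target bis(triisopropylsilyl) ether at the two guaiacyl phenols | COc1cc([C@@H](O)[C@H](CO)Oc2c(OC)cc([C@H]3OC[C@H]4[C@@H]3CO[C@@H]4c3cc(OC)c(O[C@@H](CO)[C@@H](O)c4ccc(O[C@H](CO)[C@@H](O)c5ccc(O[Si](C(C)C)(C(C)C)C(C)C)c(OC)c5)c(OC)c4)c(OC)c3)cc2OC)ccc1O[Si](C(C)C)(C(C)C)C(C)C | intermediate
31 | CNP0316493.3 (core 7S,8R,7'S,8'R; unit A 7R,8S erythro; unit B 7S,8S threo; unit C 7S,8R erythro) | COc1cc([C@@H](O)[C@H](CO)Oc2c(OC)cc([C@H]3OC[C@H]4[C@@H]3CO[C@@H]4c3cc(OC)c(O[C@@H](CO)[C@@H](O)c4ccc(O[C@H](CO)[C@@H](O)c5ccc(O)c(OC)c5)c(OC)c4)c(OC)c3)cc2OC)ccc1O | target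

**Step count and risks**

Total step count: 24. Longest linear sequence: 18 steps (1–10, 12–16, 22–24).

Steps most likely to fail:

1. Step 5 (asymmetric cyclopropanation). The carbene transfer may give poor enantiofacial control at C8', or the formyl-bearing carbene may be diverted into dimerisation or premature ring opening, because the intramolecular reaction of an α-formyl diazo ester is less documented than that of other acceptor-substituted allyl diazoacetates. The fallback sets out from 4: intramolecular cyclopropanation of the plain diazoacetate with Rh2(4R-MPPIM)4 (dirhodium tetrakis[methyl (4R)-2-oxo-3-(3-phenylpropanoyl)imidazolidine-4-carboxylate], or its enantiomer) in CH2Cl2, the best-documented catalyst class for E-cinnamyl diazoacetates, should give the formyl-free cyclopropane lactone F1. Its lactone enolate (LiN(i-Pr)2, THF, −78 °C) is then C-formylated with 2,2,2-trifluoroethyl formate at the bridgehead carbon, where the ring fusion leaves only the exo position open, and the route is rejoined at 7.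

2. Step 9 (Friedel–Crafts arylation). Reversible ionisation of either benzylic C–O bond under the Lewis acid may erode the exo configuration at C7 or C7', and O-arylation may compete with C-arylation. The fallback sets out from lactone 9: the aryllithium from the silyl-protected aryl bromide F2 (from commercial 4-bromo-2,6-dimethoxyphenol with t-BuMe2SiCl and imidazole; n-BuLi, THF, −78 °C) is added to 9 to give the keto alcohol F3. NaBH4 in MeOH reduces it to the diol F4 (either C7 epimer), and camphorsulfonic acid in CH2Cl2 closes the second ring through the benzylic cation, which should place the aryl group exo, to give the silyl-protected furofuran F5. Bu4NF with AcOH then returns to 12.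

3. Step 16 (Mitsunobu inversion on the advanced intermediate). The electron-rich benzylic alkoxyphosphonium ion may ionise, with loss of clean inversion, or eliminate to the enol ether. The fallback sets out from 20: selective silylation of the primary alcohol (t-BuMe2SiCl, imidazole, DMF) gives the 9A-silyl ether F6, and Dess–Martin periodinane oxidises the benzylic alcohol to the α-aryloxy ketone F7. Chelation-controlled reduction with Zn(BH4)2 in Et2O at −30 °C (Cram chelate through the aryloxy oxygen) should give the erythro alcohol F8, and HF·pyridine frees the erythro diol F9. Acylation with 4-nitrobenzoyl chloride, pyridine and DMAP rejoins the route at 21.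

Further compounds

F1 | step 5 | (1S,5R,6R)-6-[4-(benzyloxy)-3,5-dimethoxyphenyl]-3-oxabicyclo[3.1.0]hexan-2-one | O=C1OC[C@@H]2[C@@H](c3cc(OC)c(OCc4ccccc4)c(OC)c3)[C@H]12
F2 | step 9 | (4-bromo-2,6-dimethoxyphenoxy)(tert-butyl)dimethylsilane | COc1cc(Br)cc(OC)c1O[Si](C)(C)C(C)(C)C
F3 | step 9 | keto alcohol (8R,7'S,8'R): [(2S,3R,4R)-2-(4-benzyloxy-3,5-dimethoxyphenyl)-4-(4-tert-butyldimethylsilyloxy-3,5-dimethoxybenzoyl)tetrahydrofuran-3-yl]methanol | OC[C@H]1[C@@H](C(=O)c2cc(OC)c(O[Si](C)(C)C(C)(C)C)c(OC)c2)CO[C@@H]1c1cc(OC)c(OCc2ccccc2)c(OC)c1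
F4 | step 9 | diol from reduction of F3 (C7 carbinol, either epimer) | OC[C@H]1[C@@H](C(O)c2cc(OC)c(O[Si](C)(C)C(C)(C)C)c(OC)c2)CO[C@@H]1c1cc(OC)c(OCc2ccccc2)c(OC)c1
F5 | step 9 | (+)-syringaresinol 4'-O-benzyl 4-O-tert-butyldimethylsilyl ether | COc1cc(cc(OC)c1O[Si](C)(C)C(C)(C)C)[C@H]1OC[C@H]2[C@@H]1CO[C@@H]2c1cc(OC)c(OCc2ccccc2)c(OC)c1
F6 | step 16 | 9A-O-tert-butyldimethylsilyl ether of 20 (unit A threo) | COc1cc([C@H](O)[C@H](CO[Si](C)(C)C(C)(C)C)Oc2c(OC)cc([C@H]3OC[C@H]4[C@@H]3CO[C@@H]4c3cc(OC)c(OCC(=O)N4[C@H](Cc5ccccc5)COC4=O)c(OC)c3)cc2OC)ccc1O[Si](C(C)C)(C(C)C)C(C)C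
F7 | step 16 | C7A ketone of F6 | COc1cc(C(=O)[C@H](CO[Si](C)(C)C(C)(C)C)Oc2c(OC)cc([C@H]3OC[C@H]4[C@@H]3CO[C@@H]4c3cc(OC)c(OCC(=O)N4[C@H](Cc5ccccc5)COC4=O)c(OC)c3)cc2OC)ccc1O[Si](C(C)C)(C(C)C)C(C)C
F8 | step 16 | unit A erythro-(7R,8S) alcohol with 9A-O-tert-butyldimethylsilyl ether | COc1cc([C@@H](O)[C@H](CO[Si](C)(C)C(C)(C)C)Oc2c(OC)cc([C@H]3OC[C@H]4[C@@H]3CO[C@@H]4c3cc(OC)c(OCC(=O)N4[C@H](Cc5ccccc5)COC4=O)c(OC)c3)cc2OC)ccc1O[Si](C(C)C)(C(C)C)C(C)C
F9 | step 16 | unit A erythro-(7R,8S) diol (C7A epimer of 20) | COc1cc([C@@H](O)[C@H](CO)Oc2c(OC)cc([C@H]3OC[C@H]4[C@@H]3CO[C@@H]4c3cc(OC)c(OCC(=O)N4[C@H](Cc5ccccc5)COC4=O)c(OC)c3)cc2OC)ccc1O[Si](C(C)C)(C(C)C)C(C)C
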